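(The constants used here are made up; no experiment stands behind them.)

In 15 h, at one steady temperature, four flasks with the same charges differ in how L and G go in, and the question is how much G.Q each holds at the end.

    L ⇌ Q (K1 = 0.037, k1 = 4.23 × 10⁻⁵ s⁻¹)
    G + Q → G.Q (k2 = 6.43 M⁻¹ s⁻¹)
    E + Q → E.Q (k3 = 4.81 M⁻¹ s⁻¹)
    2 E → E2 (k4 = 0.00534 M⁻¹ s⁻¹)
    L + G.Q → L.G.Q (k5 = 0.00320 M⁻¹ s⁻¹)

| flask | L | G | E | time | remark |
|---|---|---|---|---|---|
| south | 20 mM (fed, over 10 h) | 14.0 mM | 18.0 mM | 15 h | all else is in the flask from the start; the feed brings no volume worth counting |
| north-west | 20 mM | 14.0 mM (fed, over 10 h) | 18.0 mM | 15 h | all else is in the flask from the start; the feed brings no volume worth counting |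
| north | 20 mM | 14.0 mM | 18.0 mM | 15 h | everything together at the start |
| south-west | 20 mM | 14.0 mM (in portions, 2, over 10 h) | 18.0 mM | 15 h | first portion at the start, last at 10 h |

- percentages count the L that a species holds: one L.G.Q counts as two
- for a step with 2 of a species take k times the square, and two of it per event
- run time (south): 15 h

- which flask leads in amount of G.Q, in percent of the L charged ("all alike" within 1.5 percentage points) (south / north-west / north / south-west / all alike)
- how much G.Q is there at the end, in percent of the L charged: south
- how much G.Q is there at the end, in percent of the L charged: north-west
- how much G.Q is there at the end, in percent of the L charged: north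
- how much G.Q is there at the end, in percent of the L charged: south-west

Question: where does G.Q come from? Answer: L turns slowly into Q, and each Q is taken by G, giving G.Q, or by E, giving E.Q. The way back to L, at 0.00114 s⁻¹ per Q, is slower than capture by G at its charge, at 0.0900 s⁻¹, so I leave it out.

Question: what do you carry from flask to flask? Answer: the catch share, the part of the Q formed at a given moment that goes to G. It is k2[G] divided by k2[G] + k3[E], where square brackets mean concentrations. The ratio of the two rate constants, k2/k3, is the usual selectivity factor, and the share weighs it by [G]/[E]. With G and E both at their charges, the share is 51.0%.

Question: does that share stay put? Answer: no, it drifts, since E pairs off into E2. Its half-life by step 4 alone is 1.44 h, shorter than the feed. In this kind of fall 1/[E] grows steadily with time, so after 10 h step 4 alone leaves 2.27 mM of E. South has by then gathered its fed L, so I read it at that moment, with G still at its charge, and its catch share at the end of the feed is 89.2%.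

Question: and the other flasks? Answer: they have L from the start, so I read them there. North has 51.0%, south-west with its opening portion has 34.2%, and north-west starts without G, so its share is nil. The leader is south. Shares in north-west and south-west rise as G arrives, so I do not rank those two.

Question: you held G at its charge, and a share is not an amount. Answer: agreed. G is consumed, so the south figure sits on the high side. G.Q also goes on to L.G.Q, with a half-life by step 5 alone, as charged in north, of 3.0 h, shorter than the run. So I stop at the leader and give no amounts.

The forecast names south and gives 33% for south, 27% for north-west, 32% for north and 23% for south-west. Its grounds include “Feeding L helps by letting E die off first”.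

The simulation names south, with 34.3% in south, 29.2% in north-west, 32.7% in north and 26.2% in south-west.

With the G and E that south holds at 10.0 h, 47.4% and 8.33% of their charges, the share reads 85.5%, against the reckoned 89.2%, which leaves E 10.8% of the Q. Now take south with 35 mM of G. The same reckoning, with E unchanged at 2.27 mM, gives a catch share of 95.4% and leaves E 4.63%. That neighbour ends with 38.6% of G.Q, and its E.Q stands at 4.56%, where south has 11.4%.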